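The runs were generated by integration with made-up constants; the scatter is artificial.

In the flask the partner is charged at twice the left-handed substrate, yet that is exactly one partner for each molecule of the two substrates together, so the partner is what to watch.

| flask | left-handed substrate | right-handed substrate | partner | free catalyst | remark |
|---|---|---|---|---|---|
| south-west | 30 mM | 30 mM | 40 mM | 1 mM | run made earlier |
| flask | 20 mM | 20 mM | 40.0 mM | 1.0 mM |  |

south-west run (percent of the left-handed substrate and right-handed substrate together charged)

| time / h | left-handed product / % | left-handed substrate / % |
|---|---|---|
| 0.500 | 3.9 | 45.9 |
| 1.50 | 9.1 | 39.8 |
| 3.00 | 16.2 | 32.2 |
| 4.00 | 20.8 | 28.0 |
| 6.00 | 27.2 | 21.6 |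

(standard deviation of a reading: 0.3 percentage points)

- free catalyst is single-handed; left-handed substrate and right-handed substrate are mirror images of each other, charged as a racemate, each of them at the stated concentration
- steps thought possible: free catalyst + left-handed substrate <-> catalyst intermediate A; free catalyst + right-handed substrate <-> catalyst intermediate B; partner + catalyst intermediate A -> free catalyst + left-handed product; partner + catalyst intermediate B -> free catalyst + right-handed product; partner -> decomposed reagent
- no earlier run changes the charge of free catalyst; that part of a forecast is a guess
- no earlier run changes the charge of partner; that part of a forecast is a guess

- apparent order in partner when 50 % of the left-handed substrate and right-handed substrate together are converted (percent change of the rate of making left-handed product for one percent more partner charged)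
- factor on the rate of making left-handed product when 50 % of the left-handed substrate and right-handed substrate together are converted if free catalyst is charged twice over

In the south-west run, left-handed substrate plus left-handed product stood 1.20 % of the charge short of 0.5 at 6.00 h. We read that gap as catalyst intermediate A, about 72.0 % of the catalyst, the resting state there. The rate of making left-handed product is then a rate constant times intermediate A times partner.

Each product molecule costs one partner. So we reckon for the flask the spoken-for share, the fraction of the partner charge that coupling must consume to reach 50 % conversion: 50.0 %. What remains is a difference, the charge less this share less whatever has decomposed.

One percent more partner charged adds that one percent to this small remainder, with substrates and catalyst forms taken as unchanged at equal conversion. The apparent order is therefore one over the fraction left. With nothing decomposed that gives 2.00, and any decomposition raises it, though these readings don't measure it. Twice the catalyst gives twice the rate and reaches the same conversion in about half the time, so less partner decomposes and we expect a factor above two.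

The forecast gave 1.8 and 2.1, working with “a local order of about 0.8–1”, and its order lies below our value with nothing decomposed.

The flask gives an order of 2.8 and a factor of 2.87.

    free catalyst + left-handed substrate ⇌ catalyst intermediate A (K = 490 /M, k = 1700 /M/h)
    free catalyst + right-handed substrate ⇌ catalyst intermediate B (K = 17.0 /M, k = 24000 /M/h)
    partner + catalyst intermediate A → free catalyst + left-handed product (k = 130 /M/h)
    partner + catalyst intermediate B → free catalyst + right-handed product (k = 41.0 /M/h)
    partner → decomposed reagent (k = 0.0320 /h)

That conversion comes at 11.1 h, and at 10.0 h the flask already held 7.50 mM of decomposed reagent. Taking that amount together with the spoken-for share leaves 31.2 % of the partner and an order of 3.21, higher than the flask's value. The partner itself stood at 33.9 % of its charge at 10.0 h.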